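**Strategy.** The route rests on disconnecting the O1–C8a aryl ether bond of ring C instead of the usual C2–O1 bond. Because the C5 and C8 oxygens of ring A are para to each other, ring A can be raised to a 2-acyl-5,6-dimethoxy-1,4-benzoquinone whose only unsubstituted carbon, C8a, is β to both the C5 quinone carbonyl and the C4 ketone. In one operation the preformed (S)-carbinol oxygen adds to C8a, closing ring C and regenerating the aromatic ring as the 5,8-hydroquinone, with the C2 stereocentre untouched. The precursor is the (S)-β-hydroxy ketone bearing this quinone, assembled from a Noyori-derived Weinreb amide and lithiated tetramethoxybenzene; two mild O-methylations finish the target.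

Key step: step 8

Atom labels (O1, C2, C3, C4, C4a, C5 to C8, C8a) follow flavanone numbering throughout.

Remark on the chemistry: the (S) sense of the hydrogenation in step 1 is assigned by analogy with the acetoacetate case. It would be confirmed by chiral HPLC on the hydroxy ester, and the optical purity could be raised by crystallization of the hydroxy amide if needed.

Step 1
Reactants: 1 methyl 3-(4-methoxyphenyl)-3-oxopropanoate
Product: 2 methyl (3S)-3-hydroxy-3-(4-methoxyphenyl)propanoate
Conditions: RuCl2[(R)-BINAP] (0.5 mol%), H2 (50 bar), MeOH, 40 °C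
Reagents that add atoms: none
Why: Noyori asymmetric hydrogenation of a β-keto ester, in which ketone and ester carbonyls chelate divalent ruthenium and the (R)-BINAP ligand directs hydride to the face that gives the (3S)-carbinol (the same spatial sense as acetoacetate to (R)-3-hydroxybutanoate, the descriptor changing only because aryl outranks CH2CO2Me).

Step 2
Reactants: 2 methyl (3S)-3-hydroxy-3-(4-methoxyphenyl)propanoate
Product: 3 (3S)-3-hydroxy-N-methoxy-3-(4-methoxyphenyl)-N-methylpropanamide
Conditions: MeNH(OMe)·HCl, iPrMgCl, THF, −20 to 0 °C; aq. NH4Cl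
Reagents that add atoms: N,O-dimethylhydroxylamine hydrochloride, CNOC.Cl
Why: Weinreb amide formation by aminolysis of the ester with the chloromagnesium amide should proceed at low temperature on the magnesium alkoxide of the hydroxy ester without touching the carbinol centre.

Step 3
Reactants: 3 (3S)-3-hydroxy-N-methoxy-3-(4-methoxyphenyl)-N-methylpropanamide
Product: 4 (3S)-3-[(tert-butyldimethylsilyl)oxy]-N-methoxy-3-(4-methoxyphenyl)-N-methylpropanamide
Conditions: TBSCl, imidazole, DMF, rt
Reagents that add atoms: tert-butyldimethylsilyl chloride, CC(C)(C)[Si](C)(C)Cl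
Why: Imidazole-promoted silylation of a secondary alcohol gives a silyl ether that masks the hydroxyl in the organolithium step and keeps the easily ionized p-methoxybenzylic oxygen weakly basic and hindered towards the Lewis acid of step 5.

Step 4
Reactants: 5 1,2,3,4-tetramethoxybenzene; 4 (3S)-3-[(tert-butyldimethylsilyl)oxy]-N-methoxy-3-(4-methoxyphenyl)-N-methylpropanamide
Product: 7 (3S)-3-[(tert-butyldimethylsilyl)oxy]-3-(4-methoxyphenyl)-1-(2,3,4,5-tetramethoxyphenyl)propan-1-one, via (2,3,4,5-tetramethoxyphenyl)lithium 6 (not isolated)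
Conditions: 5 (slight excess over n-BuLi), n-BuLi, TMEDA, THF, 0 °C; then 4, −78 to −20 °C; aq. NH4Cl
Reagents that add atoms: none
Why: Directed ortho-lithiation next to a methoxy group (the two ring hydrogens are equivalent) followed by Weinreb ketone synthesis, in which the aryllithium adds once to give a chelated tetrahedral adduct that releases the ketone only on work-up, places the acyl group beside the one ring carbon that keeps its hydrogen, the future C8a.

Step 5
Reactants: 7 (3S)-3-[(tert-butyldimethylsilyl)oxy]-3-(4-methoxyphenyl)-1-(2,3,4,5-tetramethoxyphenyl)propan-1-one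
Product: 8 (3S)-3-[(tert-butyldimethylsilyl)oxy]-1-(2-hydroxy-3,4,5-trimethoxyphenyl)-3-(4-methoxyphenyl)propan-1-one
Conditions: BCl3 (1.2 equiv), CH2Cl2, −78 °C; aq. NaHCO3
Reagents that add atoms: none
Why: Chelation-controlled Lewis acid demethylation, in which BCl3 is bound between the ketone oxygen and the ortho methoxy oxygen (the future C5–O), should remove only that methyl as MeCl at −78 °C and leave the other ring A ethers, the anisyl ether and the silyl ether alone.

Step 6
Reactants: 8 (3S)-3-[(tert-butyldimethylsilyl)oxy]-1-(2-hydroxy-3,4,5-trimethoxyphenyl)-3-(4-methoxyphenyl)propan-1-one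
Product: 9 (3S)-3-hydroxy-1-(2-hydroxy-3,4,5-trimethoxyphenyl)-3-(4-methoxyphenyl)propan-1-one
Conditions: HF·pyridine, pyridine, THF, 0 °C to rt
Reagents that add atoms: none
Why: Fluoride-mediated desilylation under buffered, weakly acidic conditions avoids the β-elimination that basic fluoride could cause in the aldol unit and does not involve the carbinol C–O bond, so the (S) configuration is kept.

Step 7
Reactants: 9 (3S)-3-hydroxy-1-(2-hydroxy-3,4,5-trimethoxyphenyl)-3-(4-methoxyphenyl)propan-1-one
Product: 10 2-[(3S)-3-hydroxy-3-(4-methoxyphenyl)propanoyl]-5,6-dimethoxycyclohexa-2,5-diene-1,4-dione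
Conditions: PhI(OAc)2 (1.05 equiv), MeCN/H2O (4:1), 0 °C, 15 min; cold extractive work-up, used at once
Reagents that add atoms: water, O
Why: Oxidative demethylation of a p-methoxyphenol by trivalent iodine (ligand exchange at iodine, attack of water at the para carbon C8, loss of methanol) should give the p-quinone within minutes and engages only the phenolic ring, so the anisyl ring and the secondary alcohol are left untouched and no base or fluoride ever meets the acylquinone.

Step 8
Reactants: 10 2-[(3S)-3-hydroxy-3-(4-methoxyphenyl)propanoyl]-5,6-dimethoxycyclohexa-2,5-diene-1,4-dione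
Product: 11 (2S)-5,8-dihydroxy-6,7-dimethoxy-2-(4-methoxyphenyl)chroman-4-one
Conditions: dry CH2Cl2 (0.01 M), rt, dark, argon (PPTS, 5 mol%, if closure is slow); then aq. Na2S2O4 wash
Reagents that add atoms: none
Why: The (S)-carbinol oxygen attacks C8a of the quinone, the one unsubstituted ring carbon and the β-position of both the C5 quinone carbonyl and the C4 ketone, and proton transfer followed by enolization turns the adduct into the aromatic 5,8-hydroquinone, which makes the addition irreversible. The closest known reaction type is the conjugate addition of alcohols and other heteroatom nucleophiles to C3 of 2-acyl-1,4-benzoquinones, applied here within one molecule. Ring C is closed by a 6-endo-trig oxa-Michael addition whose only new bond is O1–C8a. No stereocentre is formed and the C2–O bond set in step 1 is neither made nor broken, so the (S) configuration is carried through unchanged. The step needs site selectivity for C8a over addition–elimination at the methoxy-bearing C6 and C7 and over reversible hemiketal formation at C5, and this is secured by the double activation of C8a, by the tether (C6 could only be reached through a seven-membered ring and C7 not at all) and by the aromatization open only to the C8a adduct. High dilution in a neutral aprotic solvent favours the unimolecular closure over redox exchange between product and unreacted quinone, and the dithionite wash would return any over-oxidized flavanone to 11.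

Step 9
Reactants: 11 (2S)-5,8-dihydroxy-6,7-dimethoxy-2-(4-methoxyphenyl)chroman-4-one
Product: 12 (2S)-5-hydroxy-6,7,8-trimethoxy-2-(4-methoxyphenyl)chroman-4-one
Conditions: TMSCHN2 (hexanes), iPr2NEt, MeOH/MeCN, 0 °C to rt, argon
Reagents that add atoms: (trimethylsilyl)diazomethane, C[Si](C)(C)C=[N+]=[N-]
Why: O-Methylation of a phenol by a diazoalkane is neither oxidizing nor strongly basic, so the hydroquinone is not oxidized and ring C is not opened, and only the free C8 hydroxyl should react because the C5 hydroxyl is held in a hydrogen bond to the C4 carbonyl.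

Step 10
Reactants: 12 (2S)-5-hydroxy-6,7,8-trimethoxy-2-(4-methoxyphenyl)chroman-4-one
Product: 13 (2S)-5,6,7,8-tetramethoxy-2-(4-methoxyphenyl)chroman-4-one, the target (2S)-5,6,7,8,4'-pentamethoxyflavanone
Conditions: MeI (excess), Ag2O, CH2Cl2, 35 °C, dark
Reagents that add atoms: iodomethane, CI
Why: Purdie methylation (Ag2O activates MeI and takes up the iodide as AgI) should etherify the hydrogen-bonded C5 phenol without a soluble base, so enolization at C3 and retro-oxa-Michael opening are avoided, and it is held back to this step because Ag2O would oxidize the hydroquinone 11 to its quinone.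

**Compound list**

1 | methyl 3-(4-methoxyphenyl)-3-oxopropanoate | COc1ccc(C(=O)CC(=O)OC)cc1 | starting material
2 | methyl (3S)-3-hydroxy-3-(4-methoxyphenyl)propanoate | COc1ccc([C@@H](O)CC(=O)OC)cc1 | intermediate
3 | (3S)-3-hydroxy-N-methoxy-3-(4-methoxyphenyl)-N-methylpropanamide | COc1ccc([C@@H](O)CC(=O)N(C)OC)cc1 | intermediate
4 | (3S)-3-[(tert-butyldimethylsilyl)oxy]-N-methoxy-3-(4-methoxyphenyl)-N-methylpropanamide | COc1ccc([C@@H](O[Si](C)(C)C(C)(C)C)CC(=O)N(C)OC)cc1 | intermediate
5 | 1,2,3,4-tetramethoxybenzene | COc1ccc(OC)c(OC)c1OC | starting material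
6 | (2,3,4,5-tetramethoxyphenyl)lithium | [Li]c1cc(OC)c(OC)c(OC)c1OC | intermediate
7 | (3S)-3-[(tert-butyldimethylsilyl)oxy]-3-(4-methoxyphenyl)-1-(2,3,4,5-tetramethoxyphenyl)propan-1-one | COc1ccc([C@@H](O[Si](C)(C)C(C)(C)C)CC(=O)c2cc(OC)c(OC)c(OC)c2OC)cc1 | intermediate
8 | (3S)-3-[(tert-butyldimethylsilyl)oxy]-1-(2-hydroxy-3,4,5-trimethoxyphenyl)-3-(4-methoxyphenyl)propan-1-one | COc1ccc([C@@H](O[Si](C)(C)C(C)(C)C)CC(=O)c2cc(OC)c(OC)c(OC)c2O)cc1 | intermediate
9 | (3S)-3-hydroxy-1-(2-hydroxy-3,4,5-trimethoxyphenyl)-3-(4-methoxyphenyl)propan-1-one | COc1ccc([C@@H](O)CC(=O)c2cc(OC)c(OC)c(OC)c2O)cc1 | intermediate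
10 | 2-[(3S)-3-hydroxy-3-(4-methoxyphenyl)propanoyl]-5,6-dimethoxycyclohexa-2,5-diene-1,4-dione | COc1ccc([C@@H](O)CC(=O)C2=CC(=O)C(OC)=C(OC)C2=O)cc1 | intermediate
11 | (2S)-5,8-dihydroxy-6,7-dimethoxy-2-(4-methoxyphenyl)chroman-4-one | COc1ccc([C@@H]2CC(=O)c3c(O)c(OC)c(OC)c(O)c3O2)cc1 | intermediate
12 | (2S)-5-hydroxy-6,7,8-trimethoxy-2-(4-methoxyphenyl)chroman-4-one | COc1ccc([C@@H]2CC(=O)c3c(O)c(OC)c(OC)c(OC)c3O2)cc1 | intermediate
13 | (2S)-5,6,7,8-tetramethoxy-2-(4-methoxyphenyl)chroman-4-one | COc1ccc([C@@H]2CC(=O)c3c(OC)c(OC)c(OC)c(OC)c3O2)cc1 | target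

**Step count.** Total: 10 steps. Longest linear sequence: 10 steps (1 to 13; 5 is purchased and enters at step 4).

**Steps most likely to fail**

Step 8. Ring closure may be outpaced by intermolecular redox exchange between the closed hydroquinone and unreacted quinone, by hydration of the acylquinone, or by dehydration of the aldol unit. The fallback makes the same O1–C8a bond through a redox-neutral quinone monoketal. Setting out from diol 9, PhI(OAc)2 in MeOH at 0 °C would give 6-[(3S)-3-hydroxy-3-(4-methoxyphenyl)propanoyl]-2,3,4,4-tetramethoxycyclohexa-2,5-dien-1-one F1. Conjugate addition of the hydroxyl to the dienone carbon next to the ketal (the future C8a), on standing or with PPTS, followed by loss of methanol, aromatizes the ring. The product is the 5-hydroxy-8-methoxy flavanone, so the sequence comes back to the route at 12 and bypasses steps 7 to 9.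

Step 5. The Lewis acid may ionize or eliminate the p-methoxybenzylic silyl ether, with erosion of configuration or chalcone formation, or demethylate a second ether. The fallback brings in the ortho oxygen already differentiated. Commercial 2,3,4-trimethoxyphenol (COc1ccc(O)c(OC)c1OC) is protected with MOMCl and iPr2NEt in CH2Cl2 as 1-(methoxymethoxy)-2,3,4-trimethoxybenzene F2. Lithiation ortho to the acetal oxygen (n-BuLi, THF, 0 °C) gives [2-(methoxymethoxy)-3,4,5-trimethoxyphenyl]lithium F3. Addition to amide 4 at −78 °C gives (3S)-3-[(tert-butyldimethylsilyl)oxy]-1-[2-(methoxymethoxy)-3,4,5-trimethoxyphenyl]-3-(4-methoxyphenyl)propan-1-one F4. The acetal is then removed with ZnBr2 and n-PrSH in CH2Cl2 at 0 °C, and the route is rejoined at phenol 8.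

Step 10. Etherification of the hydrogen-bonded C5 hydroxyl may stall, or forcing it may open ring C by enolization and retro-oxa-Michael reaction, with loss of optical purity. The fallback removes the hydrogen bond and the enolizable ketone for the duration of the methylation. From 12, NaBH4 in MeOH at 0 °C would give the 2,4-cis alcohol (2S,4S)-6,7,8-trimethoxy-2-(4-methoxyphenyl)chromane-4,5-diol F5. MeI and K2CO3 in acetone then methylate the now ordinary phenol, with no ketone left to open the ring, to give (2S,4S)-5,6,7,8-tetramethoxy-2-(4-methoxyphenyl)chroman-4-ol F6. Dess–Martin periodinane with NaHCO3 in CH2Cl2 re-oxidizes the benzylic alcohol and arrives at the target 13.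

**Further compounds**

F1 | step 8 | 6-[(3S)-3-hydroxy-3-(4-methoxyphenyl)propanoyl]-2,3,4,4-tetramethoxycyclohexa-2,5-dien-1-one | COc1ccc([C@@H](O)CC(=O)C2=CC(OC)(OC)C(OC)=C(OC)C2=O)cc1
F2 | step 5 | 1-(methoxymethoxy)-2,3,4-trimethoxybenzene | COCOc1ccc(OC)c(OC)c1OC
F3 | step 5 | [2-(methoxymethoxy)-3,4,5-trimethoxyphenyl]lithium | [Li]c1cc(OC)c(OC)c(OC)c1OCOC
F4 | step 5 | (3S)-3-[(tert-butyldimethylsilyl)oxy]-1-[2-(methoxymethoxy)-3,4,5-trimethoxyphenyl]-3-(4-methoxyphenyl)propan-1-one | COc1ccc([C@@H](O[Si](C)(C)C(C)(C)C)CC(=O)c2cc(OC)c(OC)c(OC)c2OCOC)cc1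
F5 | step 10 | (2S,4S)-6,7,8-trimethoxy-2-(4-methoxyphenyl)chromane-4,5-diol | COc1ccc([C@@H]2C[C@H](O)c3c(O)c(OC)c(OC)c(OC)c3O2)cc1
F6 | step 10 | (2S,4S)-5,6,7,8-tetramethoxy-2-(4-methoxyphenyl)chroman-4-ol | COc1ccc([C@@H]2C[C@H](O)c3c(OC)c(OC)c(OC)c(OC)c3O2)cc1
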